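**Strategy.** Ring A (C1–C10) is closed last, at C7–C8, from a preformed butenolide (ring B, C6–O–C12–C11–C7). In the precursor 29, C11 carries a tributylstannylmethyl group (C13), so C7 is the γ-terminus of an allylstannane, and C8 is an aldehyde flanked by the C9 methoxy group. Chelation of the C8 carbonyl and the C9 methoxy oxygen by MgBr2 and SE2′ attack through C7 should, in one operation, form C7–C8, close the ten-membered ring, set C7 and C8, and release the C11=C13 methylene lactone with C8–OH as the only free hydroxyl. Compound 29 is linear: both ring-cis trisubstituted alkenes, C14–OTBS, C15–OTBDPS, and the (6R)-butenolide.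

Key step: step 21

Remark: positions are quoted in germacrane numbering (ring A C1–C10, lactone carbons C11–C13, C14 on C10, C15 on C4); TES = triethylsilyl, TBS = tert-butyldimethylsilyl, TBDPS = tert-butyldiphenylsilyl, PMB = 4-methoxybenzyl; (S)-but-3-ene-1,2-diol and the simple reagents are assumed to be purchasable.

**Route**

Step 1
Reactants: 1 (S)-but-3-ene-1,2-diol
Product: 2 (S)-3,4-bis(TESO)but-1-ene
Conditions: Et3SiCl (2.4 equiv), imidazole, DMF, 0 °C to rt
Reagents that add atoms: chlorotriethylsilane, CC[Si](Cl)(CC)CC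
Why: Silylation of both hydroxyls with a silyl chloride and imidazole; the future C6 stereocentre comes unchanged from the chiral-pool diol.

Step 2
Reactants: 2 (S)-3,4-bis(TESO)but-1-ene
Product: 3 (S)-2-(TESO)but-3-enal
Conditions: (COCl)2, DMSO, CH2Cl2, −78 to −35 °C; then iPr2NEt, −78 °C; used crude at once
Reagents that add atoms: none
Why: Swern oxidation applied to the bis-silyl ether, a known selective oxidative desilylation in which the activated sulfonium species exchanges the less hindered primary triethylsilyl ether and oxidises C5 to the aldehyde while the secondary ether at C6 stays.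

Step 3
Reactants: 4 ethyl (triphenylphosphoranylidene)acetate; 5 3-bromo-1,1-dimethoxypropane
Product: 7 ethyl 5,5-dimethoxy-2-(triphenylphosphoranylidene)pentanoate, via phosphonium bromide 6 (not isolated)
Conditions: NaI (cat.), MeCN, reflux; then NaOH (aq), CH2Cl2, rt
Reagents that add atoms: none
Why: C-alkylation of a stabilised phosphorus ylide by a primary halide and deprotonation of the resulting salt give the α-substituted ester ylide that carries C1–C4 and C15.

Step 4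
Reactants: 3 (S)-2-(TESO)but-3-enal; 7 ethyl 5,5-dimethoxy-2-(triphenylphosphoranylidene)pentanoate
Product: 8 ethyl (2E,4S)-2-(3,3-dimethoxypropyl)-4-(TESO)hexa-2,5-dienoate
Conditions: CH2Cl2, rt
Reagents that add atoms: none
Why: Wittig olefination with an α-substituted ester-stabilised ylide should give the (E)-enoate (C6 trans to the ester carbon C15, hence cis to C3) under neutral conditions that should not epimerise the α-silyloxy centre C6.

Step 5
Reactants: 8 ethyl (2E,4S)-2-(3,3-dimethoxypropyl)-4-(TESO)hexa-2,5-dienoate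
Product: 9 (2E,4S)-2-(3,3-dimethoxypropyl)-4-(TESO)hexa-2,5-dien-1-ol
Conditions: iBu2AlH (2.2 equiv), CH2Cl2, −78 °C; aq. potassium sodium tartrate
Reagents that add atoms: none
Why: 1,2-Reduction of the conjugated ester to the allylic alcohol (C15) with diisobutylaluminium hydride, which leaves the acetal and the silyl ether alone.

Step 6
Reactants: 9 (2E,4S)-2-(3,3-dimethoxypropyl)-4-(TESO)hexa-2,5-dien-1-ol
Product: 10 (2E,4S)-1-(TBDPSO)-2-(3,3-dimethoxypropyl)-4-(TESO)hexa-2,5-diene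
Conditions: TBDPSCl, imidazole, CH2Cl2, 0 °C to rt
Reagents that add atoms: tert-butyl(chloro)diphenylsilane, CC(C)(C)[Si](Cl)(c1ccccc1)c1ccccc1
Why: Standard silylation of the only free (primary allylic) hydroxyl.

Step 7
Reactants: 10 (2E,4S)-1-(TBDPSO)-2-(3,3-dimethoxypropyl)-4-(TESO)hexa-2,5-diene
Product: 12 (4E,6S)-4-(TBDPSO-methyl)-6-(TESO)octa-4,7-dienal, via collidinium triflate 11 (not isolated)
Conditions: Et3SiOTf, 2,4,6-collidine, CH2Cl2, 0 °C; then H2O
Reagents that add atoms: 2,4,6-trimethylpyridine, Cc1cc(C)nc(C)c1 (in intermediate 11); triethylsilyl trifluoromethanesulfonate, CC[Si](CC)(CC)OS(=O)(=O)C(F)(F)F (counter-ion of 11); water, O (carbonyl oxygen of 12)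
Why: Chemoselective acetal cleavage by the silyl triflate/pyridine-base method, in which the dimethyl acetal is converted into a pyridinium salt that water hydrolyses to the C1 aldehyde without protic acid, so the two silyl ethers should survive.

Step 8
Reactants: 13 4-methoxybenzyl alcohol; 14 methyl 4-chloro-3-oxobutanoate
Product: 15 methyl 4-(PMBO)-3-oxobutanoate
Conditions: NaH (2.2 equiv), THF, 0 °C to rt; then 1 M HCl
Reagents that add atoms: none
Why: Williamson etherification in which the second equivalent of hydride holds the β-keto ester as its enolate while the alkoxide displaces the chloride.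

Step 9
Reactants: 15 methyl 4-(PMBO)-3-oxobutanoate
Product: 16 methyl (S)-3-hydroxy-4-(PMBO)butanoate
Conditions: H2 (50 atm), RuCl2[(R)-BINAP] (0.5 mol%), MeOH, 80 °C
Reagents that add atoms: none
Why: Noyori asymmetric hydrogenation of a β-keto ester, in which the divalent ruthenium–(R)-BINAP catalyst should reduce the chelated ketone from one face and set C9 as the (S)-carbinol (the spatial sense in which it gives (R)-3-hydroxybutanoate from acetoacetate).

Step 10
Reactants: 16 methyl (S)-3-hydroxy-4-(PMBO)butanoate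
Product: 17 methyl (S)-3-methoxy-4-(PMBO)butanoate
Conditions: Me3OBF4, 1,8-bis(dimethylamino)naphthalene, CH2Cl2, rt
Reagents that add atoms: trimethyloxonium tetrafluoroborate, C[O+](C)C.F[B-](F)(F)F
Why: O-Methylation with an oxonium salt and a non-nucleophilic base avoids the β-elimination and retro-aldol pathways that a β-hydroxy ester would follow under alkoxide conditions; C9 is not touched.

Step 11
Reactants: 17 methyl (S)-3-methoxy-4-(PMBO)butanoate; 12 (4E,6S)-4-(TBDPSO-methyl)-6-(TESO)octa-4,7-dienal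
Product: 18 methyl (6E,8S)-3-hydroxy-2-[(1S)-1-methoxy-2-(PMBO)ethyl]-6-(TBDPSO-methyl)-8-(TESO)deca-6,9-dienoate (mixture at C2 and C3 of this name)
Conditions: LiN(iPr)2, THF, −78 °C; then 12, −78 °C; NH4Cl (aq) at −78 °C
Reagents that add atoms: none
Why: Aldol addition of the lithium ester enolate (C10) to the C1 aldehyde, run at −78 °C where the β-methoxy enolate should add before it can eliminate methoxide; the two new centres are formed without control and both disappear in step 12.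

Step 12
Reactants: 18 methyl (6E,8S)-3-hydroxy-2-[(1S)-1-methoxy-2-(PMBO)ethyl]-6-(TBDPSO-methyl)-8-(TESO)deca-6,9-dienoate
Product: 20 methyl (2E,6E,8S)-2-[(1S)-1-methoxy-2-(PMBO)ethyl]-6-(TBDPSO-methyl)-8-(TESO)deca-2,6,9-trienoate, via mesylate 19 (not isolated)
Conditions: MsCl, Et3N, CH2Cl2, 0 °C; then DBU, 0 °C to rt
Reagents that add atoms: methanesulfonyl chloride, CS(=O)(=O)Cl (in intermediate 19)
Why: Mesylation and E1cB elimination should give the thermodynamically preferred (E)-2-alkylidene ester (C2 trans to the ester carbon C14, hence ring-cis to C9), the mesylate leaving far faster than the β-methoxy group.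

Step 13
Reactants: 20 methyl (2E,6E,8S)-2-[(1S)-1-methoxy-2-(PMBO)ethyl]-6-(TBDPSO-methyl)-8-(TESO)deca-2,6,9-trienoate
Product: 21 (2Z,6E,8S)-2-[(1S)-1-methoxy-2-(PMBO)ethyl]-6-(TBDPSO-methyl)-8-(TESO)deca-2,6,9-trien-1-ol
Conditions: iBu2AlH (2.2 equiv), CH2Cl2, −78 °C; aq. potassium sodium tartrate
Reagents that add atoms: none
Why: 1,2-Reduction of the enoate to the C14 allylic alcohol with diisobutylaluminium hydride; ethers and silyl ethers are inert.

Step 14
Reactants: 21 (2Z,6E,8S)-2-[(1S)-1-methoxy-2-(PMBO)ethyl]-6-(TBDPSO-methyl)-8-(TESO)deca-2,6,9-trien-1-ol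
Product: 22 (2Z,6E,8S)-1-(TBSO)-2-[(1S)-1-methoxy-2-(PMBO)ethyl]-6-(TBDPSO-methyl)-8-(TESO)deca-2,6,9-triene
Conditions: TBSCl, imidazole, CH2Cl2, rt
Reagents that add atoms: tert-butyl(chloro)dimethylsilane, CC(C)(C)[Si](C)(C)Cl
Why: Standard silylation of the only free hydroxyl gives the C14 ether that is later removed before the C15 ether.

Step 15
Reactants: 22 (2Z,6E,8S)-1-(TBSO)-2-[(1S)-1-methoxy-2-(PMBO)ethyl]-6-(TBDPSO-methyl)-8-(TESO)deca-2,6,9-triene
Product: 23 (3S,4E,8Z,10S)-5-(TBDPSO-methyl)-9-(TBSO-methyl)-10-methoxy-11-(PMBO)undeca-1,4,8-trien-3-ol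
Conditions: pyridinium p-toluenesulfonate (0.1 equiv), MeOH/CH2Cl2, 0 °C
Reagents that add atoms: none
Why: Acid-catalysed methanolysis cleaves the triethylsilyl ether much faster than the tert-butyl-substituted silyl ethers and frees only the C6 hydroxyl.

Step 16
Reactants: 23 (3S,4E,8Z,10S)-5-(TBDPSO-methyl)-9-(TBSO-methyl)-10-methoxy-11-(PMBO)undeca-1,4,8-trien-3-ol; 24 2-(bromomethyl)acrylic acid
Product: 25 (3S,4E,8Z,10S)-5-(TBDPSO-methyl)-9-(TBSO-methyl)-10-methoxy-11-(PMBO)undeca-1,4,8-trien-3-yl 2-(bromomethyl)prop-2-enoate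
Conditions: DCC, DMAP (5 mol%), CH2Cl2, 0 °C
Reagents that add atoms: none
Why: Steglich esterification of the secondary C6 alcohol proceeds with retention since the C6–O bond is not broken; low temperature and little DMAP limit attack on the allylic bromide.

Step 17
Reactants: 25 (3S,4E,8Z,10S)-5-(TBDPSO-methyl)-9-(TBSO-methyl)-10-methoxy-11-(PMBO)undeca-1,4,8-trien-3-yl 2-(bromomethyl)prop-2-enoate
Product: 26 (5R)-3-(bromomethyl)-5-[(1E,5Z,7S)-2-(TBDPSO-methyl)-6-(TBSO-methyl)-7-methoxy-8-(PMBO)octa-1,5-dien-1-yl]furan-2(5H)-one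
Conditions: second-generation Hoveyda–Grubbs catalyst RuCl2(H2IMes)(=CH-C6H4-2-OiPr) (10 mol%), toluene (0.005 M), 80 °C
Reagents that add atoms: none
Why: Ring-closing metathesis between the C7 vinyl group and the 1,1-disubstituted acrylate closes ring B with loss of ethene; the catalyst should load on the monosubstituted vinyl group, the two trisubstituted alkenes are too hindered to compete, and a phosphine-free catalyst cannot be alkylated by the bromide.

Step 18
Reactants: 26 (5R)-3-(bromomethyl)-5-[(1E,5Z,7S)-2-(TBDPSO-methyl)-6-(TBSO-methyl)-7-methoxy-8-(PMBO)octa-1,5-dien-1-yl]furan-2(5H)-one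
Product: 27 (5R)-3-(bromomethyl)-5-[(1E,5Z,7S)-2-(TBDPSO-methyl)-6-(TBSO-methyl)-8-hydroxy-7-methoxyocta-1,5-dien-1-yl]furan-2(5H)-one
Conditions: DDQ, CH2Cl2/pH 7 phosphate buffer, 0 °C
Reagents that add atoms: none
Why: Oxidative cleavage of the 4-methoxybenzyl ether frees the C8 hydroxyl under neutral conditions, before tin is introduced, because an allylstannane would not tolerate the quinone.

Step 19
Reactants: 27 (5R)-3-(bromomethyl)-5-[(1E,5Z,7S)-2-(TBDPSO-methyl)-6-(TBSO-methyl)-8-hydroxy-7-methoxyocta-1,5-dien-1-yl]furan-2(5H)-one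
Product: 28 (5R)-5-[(1E,5Z,7S)-2-(TBDPSO-methyl)-6-(TBSO-methyl)-8-hydroxy-7-methoxyocta-1,5-dien-1-yl]-3-[(tributylstannyl)methyl]furan-2(5H)-one
Conditions: (Bu3Sn)2 (1.3 equiv), Pd2(dba)3 (2.5 mol%), THF, 0 °C to rt
Reagents that add atoms: hexabutylditin, CCCC[Sn](CCCC)(CCCC)[Sn](CCCC)(CCCC)CCCC
Why: Zerovalent-palladium-catalysed stannylation of an allylic bromide with a distannane (oxidative addition, Sn–Sn transmetalation, reductive elimination at the unhindered C13 terminus) should give the conjugated primary allylstannane under neutral conditions that spare the base-sensitive butenolide.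

Step 20
Reactants: 28 (5R)-5-[(1E,5Z,7S)-2-(TBDPSO-methyl)-6-(TBSO-methyl)-8-hydroxy-7-methoxyocta-1,5-dien-1-yl]-3-[(tributylstannyl)methyl]furan-2(5H)-one
Product: 29 (2S,3Z,7E)-3-(TBSO-methyl)-7-(TBDPSO-methyl)-2-methoxy-8-{(2R)-5-oxo-4-[(tributylstannyl)methyl]-2,5-dihydrofuran-2-yl}octa-3,7-dienal
Conditions: Dess–Martin periodinane, NaHCO3, CH2Cl2, 0 °C; short silica pad, used at once
Reagents that add atoms: none
Why: Dess–Martin oxidation under bicarbonate buffering gives the α-methoxy aldehyde without amine base, so C9 should not epimerise and the C10=C1 alkene should not move into conjugation.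

Step 21
Reactants: 29 (2S,3Z,7E)-3-(TBSO-methyl)-7-(TBDPSO-methyl)-2-methoxy-8-{(2R)-5-oxo-4-[(tributylstannyl)methyl]-2,5-dihydrofuran-2-yl}octa-3,7-dienal
Product: 30 (3aR,4S,5S,6Z,10E,11aR)-6-(TBSO-methyl)-10-(TBDPSO-methyl)-4-hydroxy-5-methoxy-3-methylidene-3a,4,5,8,9,11a-hexahydrocyclodeca[b]furan-2(3H)-one
Conditions: MgBr2·OEt2 (4 equiv), CH2Cl2, −20 °C to rt, slow addition of 29 to 0.002 M
Reagents that add atoms: none
Why: Proposed new method: MgBr2 should tie the C8 carbonyl oxygen and the C9 methoxy oxygen into a five-membered chelate, the allylstannane Sn–C13–C11=C7 should then add through C7 in an open (non-cyclic) SE2′ transition state, and loss of Bu3SnBr should leave the C11=C13 methylene lactone directly. The closest known reaction types are Lewis-acid-promoted intramolecular allylstannane–aldehyde macrocyclisations, chelation-controlled additions of allylstannanes to α-alkoxy aldehydes with MgBr2, and additions of 2-(stannylmethyl)acrylates to aldehydes; a stannane embedded in a butenolide has not been used this way, which is why the step is marked. Ring A closes in a 10-exo-trig mode (C7 onto the C8 carbonyl, oxygen outside the ring), helped by the two ring-cis alkenes and the flat butenolide, which fold the chain. C7 is controlled by the C6 stereocentre of ring B: the aldehyde has to reach the butenolide face anti to the C5 alkenyl group, which gives the trans lactone (H-6 and H-7 trans). C8 is controlled by the chelate, in which C7 enters anti to C10 so that C8–OH and C9–OMe become syn, and by the open transition state, which sets C6 and the C8 oxygen syn along C11–C7–C8–C9. The step needs γ-selectivity (C7, not C13), secured by the SE2′ course of a primary allylstannane, and it needs the three facial preferences to coincide, for which the antiperiplanar C7–C8–C9–C10 torsion demanded by the chelate is a normal torsion of a ten-membered ring; slow addition at high dilution keeps the reaction intramolecular.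

Step 22
Reactants: 30 (3aR,4S,5S,6Z,10E,11aR)-6-(TBSO-methyl)-10-(TBDPSO-methyl)-4-hydroxy-5-methoxy-3-methylidene-3a,4,5,8,9,11a-hexahydrocyclodeca[b]furan-2(3H)-one; 31 methacrylic anhydride
Product: 32 (3aS,4S,5S,6Z,10E,11aR)-6-(TBSO-methyl)-10-(TBDPSO-methyl)-5-methoxy-3-methylidene-2-oxo-2,3,3a,4,5,8,9,11a-octahydrocyclodeca[b]furan-4-yl 2-methylprop-2-enoate
Conditions: Et3N, DMAP (cat.), CH2Cl2, 0 °C to rt
Reagents that add atoms: none
Why: DMAP-catalysed acylation of the only free hydroxyl (C8) with the anhydride, with retention at C8; acylating first prevents a later lactol between C8–OH and the C14 aldehyde.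

Step 23
Reactants: 32 (3aS,4S,5S,6Z,10E,11aR)-6-(TBSO-methyl)-10-(TBDPSO-methyl)-5-methoxy-3-methylidene-2-oxo-2,3,3a,4,5,8,9,11a-octahydrocyclodeca[b]furan-4-yl 2-methylprop-2-enoate
Product: 33 (3aS,4S,5S,6Z,10E,11aR)-10-(TBDPSO-methyl)-6-(hydroxymethyl)-5-methoxy-3-methylidene-2-oxo-2,3,3a,4,5,8,9,11a-octahydrocyclodeca[b]furan-4-yl 2-methylprop-2-enoate
Conditions: pyridinium p-toluenesulfonate (0.2 equiv), MeOH, rt
Reagents that add atoms: none
Why: Acid-catalysed methanolysis removes the primary TBS ether (C14) while the much more acid-stable TBDPS ether (C15), the esters and the methylene lactone are left.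

Step 24
Reactants: 33 (3aS,4S,5S,6Z,10E,11aR)-10-(TBDPSO-methyl)-6-(hydroxymethyl)-5-methoxy-3-methylidene-2-oxo-2,3,3a,4,5,8,9,11a-octahydrocyclodeca[b]furan-4-yl 2-methylprop-2-enoate
Product: 34 (3aS,4S,5S,6E,10E,11aR)-10-(TBDPSO-methyl)-6-formyl-5-methoxy-3-methylidene-2-oxo-2,3,3a,4,5,8,9,11a-octahydrocyclodeca[b]furan-4-yl 2-methylprop-2-enoate
Conditions: MnO2 (excess), CH2Cl2, rt
Reagents that add atoms: none
Why: Neutral oxidation of the allylic alcohol with MnO2 gives the C14 enal without touching the other functions; the alkene geometry is fixed by the ring.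

Step 25
Reactants: 34 (3aS,4S,5S,6E,10E,11aR)-10-(TBDPSO-methyl)-6-formyl-5-methoxy-3-methylidene-2-oxo-2,3,3a,4,5,8,9,11a-octahydrocyclodeca[b]furan-4-yl 2-methylprop-2-enoate
Product: 35 (3aS,4S,5S,6E,10E,11aR)-6-formyl-10-(hydroxymethyl)-5-methoxy-3-methylidene-2-oxo-2,3,3a,4,5,8,9,11a-octahydrocyclodeca[b]furan-4-yl 2-methylprop-2-enoate (target)
Conditions: HF·pyridine, pyridine, THF, 0 °C to rt
Reagents that add atoms: none
Why: Fluoride-mediated desilylation under buffered, weakly acidic conditions frees the C15 hydroxyl without the base that would endanger the enal, the methacrylate and the methylene lactone.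

**Compound list**

1 | (S)-but-3-ene-1,2-diol | OC[C@@H](O)C=C | starting material
2 | (S)-3,4-bis(triethylsilyloxy)but-1-ene | CC[Si](CC)(CC)OC[C@@H](O[Si](CC)(CC)CC)C=C | intermediate
3 | (S)-2-(triethylsilyloxy)but-3-enal | O=C[C@@H](O[Si](CC)(CC)CC)C=C | intermediate
4 | ethyl (triphenylphosphoranylidene)acetate | CCOC(=O)C=P(c1ccccc1)(c1ccccc1)c1ccccc1 | starting material
5 | 3-bromo-1,1-dimethoxypropane | COC(CCBr)OC | starting material
6 | (1-ethoxy-5,5-dimethoxy-1-oxopentan-2-yl)triphenylphosphonium bromide | CCOC(=O)C(CCC(OC)OC)[P+](c1ccccc1)(c1ccccc1)c1ccccc1.[Br-] | intermediate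
7 | ethyl 5,5-dimethoxy-2-(triphenylphosphoranylidene)pentanoate | CCOC(=O)C(CCC(OC)OC)=P(c1ccccc1)(c1ccccc1)c1ccccc1 | intermediate
8 | ethyl (2E,4S)-2-(3,3-dimethoxypropyl)-4-(triethylsilyloxy)hexa-2,5-dienoate | CCOC(=O)/C(CCC(OC)OC)=C/[C@@H](O[Si](CC)(CC)CC)C=C | intermediate
9 | (2E,4S)-2-(3,3-dimethoxypropyl)-4-(triethylsilyloxy)hexa-2,5-dien-1-ol | OC/C(CCC(OC)OC)=C/[C@@H](O[Si](CC)(CC)CC)C=C | intermediate
10 | (2E,4S)-1-(tert-butyldiphenylsilyloxy)-2-(3,3-dimethoxypropyl)-4-(triethylsilyloxy)hexa-2,5-diene | CC(C)(C)[Si](c1ccccc1)(c1ccccc1)OC/C(CCC(OC)OC)=C/[C@@H](O[Si](CC)(CC)CC)C=C | intermediate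
11 | 1-[(4E,6S)-4-(TBDPSO-methyl)-1-methoxy-6-(TESO)octa-4,7-dien-1-yl]-2,4,6-trimethylpyridinium triflate | COC(CC/C(CO[Si](c1ccccc1)(c1ccccc1)C(C)(C)C)=C\[C@@H](O[Si](CC)(CC)CC)C=C)[n+]1c(C)cc(C)cc1C.[O-]S(=O)(=O)C(F)(F)F | intermediate
12 | (4E,6S)-4-(TBDPSO-methyl)-6-(TESO)octa-4,7-dienal | O=CCC/C(CO[Si](c1ccccc1)(c1ccccc1)C(C)(C)C)=C\[C@@H](O[Si](CC)(CC)CC)C=C | intermediate
13 | 4-methoxybenzyl alcohol | COc1ccc(CO)cc1 | starting material
14 | methyl 4-chloro-3-oxobutanoate | COC(=O)CC(=O)CCl | starting material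
15 | methyl 4-(4-methoxybenzyloxy)-3-oxobutanoate | COC(=O)CC(=O)COCc1ccc(OC)cc1 | intermediate
16 | methyl (S)-3-hydroxy-4-(4-methoxybenzyloxy)butanoate | COC(=O)C[C@H](O)COCc1ccc(OC)cc1 | intermediate
17 | methyl (S)-3-methoxy-4-(4-methoxybenzyloxy)butanoate | COC(=O)C[C@H](OC)COCc1ccc(OC)cc1 | intermediate
18 | methyl (6E,8S)-3-hydroxy-2-[(1S)-1-methoxy-2-(PMBO)ethyl]-6-(TBDPSO-methyl)-8-(TESO)deca-6,9-dienoate (mixture at C2 and C3) | COC(=O)C(C(O)CC/C(CO[Si](c1ccccc1)(c1ccccc1)C(C)(C)C)=C\[C@@H](O[Si](CC)(CC)CC)C=C)[C@H](OC)COCc1ccc(OC)cc1 | intermediate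
19 | 3-O-methanesulfonate of 18 | COC(=O)C(C(OS(C)(=O)=O)CC/C(CO[Si](c1ccccc1)(c1ccccc1)C(C)(C)C)=C\[C@@H](O[Si](CC)(CC)CC)C=C)[C@H](OC)COCc1ccc(OC)cc1 | intermediate
20 | methyl (2E,6E,8S)-2-[(1S)-1-methoxy-2-(PMBO)ethyl]-6-(TBDPSO-methyl)-8-(TESO)deca-2,6,9-trienoate | COC(=O)/C(=C/CC/C(CO[Si](c1ccccc1)(c1ccccc1)C(C)(C)C)=C\[C@@H](O[Si](CC)(CC)CC)C=C)[C@H](OC)COCc1ccc(OC)cc1 | intermediate
21 | (2Z,6E,8S)-2-[(1S)-1-methoxy-2-(PMBO)ethyl]-6-(TBDPSO-methyl)-8-(TESO)deca-2,6,9-trien-1-ol | OC/C(=C/CC/C(CO[Si](c1ccccc1)(c1ccccc1)C(C)(C)C)=C\[C@@H](O[Si](CC)(CC)CC)C=C)[C@H](OC)COCc1ccc(OC)cc1 | intermediate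
22 | (2Z,6E,8S)-1-(TBSO)-2-[(1S)-1-methoxy-2-(PMBO)ethyl]-6-(TBDPSO-methyl)-8-(TESO)deca-2,6,9-triene | CC(C)(C)[Si](C)(C)OC/C(=C/CC/C(CO[Si](c1ccccc1)(c1ccccc1)C(C)(C)C)=C\[C@@H](O[Si](CC)(CC)CC)C=C)[C@H](OC)COCc1ccc(OC)cc1 | intermediate
23 | (3S,4E,8Z,10S)-5-(TBDPSO-methyl)-9-(TBSO-methyl)-10-methoxy-11-(PMBO)undeca-1,4,8-trien-3-ol | CC(C)(C)[Si](C)(C)OC/C(=C/CC/C(CO[Si](c1ccccc1)(c1ccccc1)C(C)(C)C)=C\[C@@H](O)C=C)[C@H](OC)COCc1ccc(OC)cc1 | intermediate
24 | 2-(bromomethyl)acrylic acid | OC(=O)C(=C)CBr | starting material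
25 | (3S,4E,8Z,10S)-5-(TBDPSO-methyl)-9-(TBSO-methyl)-10-methoxy-11-(PMBO)undeca-1,4,8-trien-3-yl 2-(bromomethyl)prop-2-enoate | CC(C)(C)[Si](C)(C)OC/C(=C/CC/C(CO[Si](c1ccccc1)(c1ccccc1)C(C)(C)C)=C\[C@@H](OC(=O)C(=C)CBr)C=C)[C@H](OC)COCc1ccc(OC)cc1 | intermediate
26 | (5R)-3-(bromomethyl)-5-[(1E,5Z,7S)-2-(TBDPSO-methyl)-6-(TBSO-methyl)-7-methoxy-8-(PMBO)octa-1,5-dien-1-yl]furan-2(5H)-one | CC(C)(C)[Si](C)(C)OC/C(=C/CC/C(CO[Si](c1ccccc1)(c1ccccc1)C(C)(C)C)=C\[C@H]1OC(=O)C(CBr)=C1)[C@H](OC)COCc1ccc(OC)cc1 | intermediate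
27 | (5R)-3-(bromomethyl)-5-[(1E,5Z,7S)-2-(TBDPSO-methyl)-6-(TBSO-methyl)-8-hydroxy-7-methoxyocta-1,5-dien-1-yl]furan-2(5H)-one | CC(C)(C)[Si](C)(C)OC/C(=C/CC/C(CO[Si](c1ccccc1)(c1ccccc1)C(C)(C)C)=C\[C@H]1OC(=O)C(CBr)=C1)[C@H](OC)CO | intermediate
28 | (5R)-5-[(1E,5Z,7S)-2-(TBDPSO-methyl)-6-(TBSO-methyl)-8-hydroxy-7-methoxyocta-1,5-dien-1-yl]-3-[(tributylstannyl)methyl]furan-2(5H)-one | CC(C)(C)[Si](C)(C)OC/C(=C/CC/C(CO[Si](c1ccccc1)(c1ccccc1)C(C)(C)C)=C\[C@H]1OC(=O)C(C[Sn](CCCC)(CCCC)CCCC)=C1)[C@H](OC)CO | intermediate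
29 | (2S,3Z,7E)-3-(TBSO-methyl)-7-(TBDPSO-methyl)-2-methoxy-8-{(2R)-5-oxo-4-[(tributylstannyl)methyl]-2,5-dihydrofuran-2-yl}octa-3,7-dienal | O=C[C@@H](OC)/C(CO[Si](C)(C)C(C)(C)C)=C\CC/C(CO[Si](c1ccccc1)(c1ccccc1)C(C)(C)C)=C\[C@H]2OC(=O)C(C[Sn](CCCC)(CCCC)CCCC)=C2 | intermediate
30 | (3aR,4S,5S,6Z,10E,11aR)-6-(TBSO-methyl)-10-(TBDPSO-methyl)-4-hydroxy-5-methoxy-3-methylidene-3a,4,5,8,9,11a-hexahydrocyclodeca[b]furan-2(3H)-one | O[C@H]1[C@H]2C(=C)C(=O)O[C@@H]2/C=C(/CO[Si](c3ccccc3)(c3ccccc3)C(C)(C)C)CC/C=C(/CO[Si](C)(C)C(C)(C)C)[C@@H]1OC | intermediate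
31 | methacrylic anhydride | CC(=C)C(=O)OC(=O)C(C)=C | starting material
32 | (3aS,4S,5S,6Z,10E,11aR)-6-(TBSO-methyl)-10-(TBDPSO-methyl)-5-methoxy-3-methylidene-2-oxo-2,3,3a,4,5,8,9,11a-octahydrocyclodeca[b]furan-4-yl 2-methylprop-2-enoate | C=C(C)C(=O)O[C@H]1[C@H]2C(=C)C(=O)O[C@@H]2/C=C(/CO[Si](c3ccccc3)(c3ccccc3)C(C)(C)C)CC/C=C(/CO[Si](C)(C)C(C)(C)C)[C@@H]1OC | intermediate
33 | (3aS,4S,5S,6Z,10E,11aR)-10-(TBDPSO-methyl)-6-(hydroxymethyl)-5-methoxy-3-methylidene-2-oxo-2,3,3a,4,5,8,9,11a-octahydrocyclodeca[b]furan-4-yl 2-methylprop-2-enoate | C=C(C)C(=O)O[C@H]1[C@H]2C(=C)C(=O)O[C@@H]2/C=C(/CO[Si](c3ccccc3)(c3ccccc3)C(C)(C)C)CC/C=C(/CO)[C@@H]1OC | intermediate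
34 | (3aS,4S,5S,6E,10E,11aR)-10-(TBDPSO-methyl)-6-formyl-5-methoxy-3-methylidene-2-oxo-2,3,3a,4,5,8,9,11a-octahydrocyclodeca[b]furan-4-yl 2-methylprop-2-enoate | C=C(C)C(=O)O[C@H]1[C@H]2C(=C)C(=O)O[C@@H]2/C=C(/CO[Si](c3ccccc3)(c3ccccc3)C(C)(C)C)CC/C=C(/C=O)[C@@H]1OC | intermediate
35 | (3aS,4S,5S,6E,10E,11aR)-6-formyl-10-(hydroxymethyl)-5-methoxy-3-methylidene-2-oxo-2,3,3a,4,5,8,9,11a-octahydrocyclodeca[b]furan-4-yl 2-methylprop-2-enoate | C=C(C)C(=O)O[C@H]1[C@H]2C(=C)C(=O)O[C@@H]2/C=C(/CO)CC/C=C(/C=O)[C@@H]1OC | target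

**Step count**

Total: 25 steps. Longest linear sequence: 21 steps (from 1 through steps 1, 2, 4–7 and 11–25); the ylide (step 3) and the C8–C10/C14 ester (steps 8–10) are side branches.

**Steps most likely to fail**

Step 21 (key step, proposed new method). The ester-conjugated stannane may be too weak a nucleophile under MgBr2 activation, so that the aldehyde epimerises at C9, slides into conjugation or oligomerises before the ring closes; alternatively the closure may not follow the chelate at C8.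

Step 19 (stannylation). Tin may be delivered to C7 instead of C13, the product may couple with unreacted bromide (Stille-type allyl–allyl coupling), or zerovalent palladium may ionise the doubly allylic C6–O bond of the lactone. The fallback sets out from 27 and comes back at 28 by a palladium-free, umpoled route: zinc dust and Bu3SnCl in THF/aqueous NH4Cl (Barbier-type stannylation, the allylzinc formed from the bromide being trapped by the tin chloride). This fallback makes no new compound (F0).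

Step 17 (ring-closing metathesis). Closure onto the electron-poor 1,1-disubstituted acrylate may be slow and the allylic bromide may destroy the catalyst before the trisubstituted butenolide forms. The fallback sets out from 23 and carries an acetate instead of the bromide through the metathesis. Steglich esterification of 23 with 2-(acetoxymethyl)acrylic acid should give (3S,4E,8Z,10S)-5-(TBDPSO-methyl)-9-(TBSO-methyl)-10-methoxy-11-(PMBO)undeca-1,4,8-trien-3-yl 2-(acetoxymethyl)prop-2-enoate F1. Ring-closing metathesis with the same catalyst should give (5R)-3-(acetoxymethyl)-5-[(1E,5Z,7S)-2-(TBDPSO-methyl)-6-(TBSO-methyl)-7-methoxy-8-(PMBO)octa-1,5-dien-1-yl]furan-2(5H)-one F2. DDQ should then free the C8 hydroxyl to give (5R)-3-(acetoxymethyl)-5-[(1E,5Z,7S)-2-(TBDPSO-methyl)-6-(TBSO-methyl)-8-hydroxy-7-methoxyocta-1,5-dien-1-yl]furan-2(5H)-one F3. Zerovalent-palladium-catalysed stannylation of the allylic acetate with hexabutylditin comes back to the route at 28.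

Further compounds
F0 | step 19 | none | none
F1 | step 17 | (3S,4E,8Z,10S)-5-(TBDPSO-methyl)-9-(TBSO-methyl)-10-methoxy-11-(PMBO)undeca-1,4,8-trien-3-yl 2-(acetoxymethyl)prop-2-enoate | CC(C)(C)[Si](C)(C)OC/C(=C/CC/C(CO[Si](c1ccccc1)(c1ccccc1)C(C)(C)C)=C\[C@@H](OC(=O)C(=C)COC(C)=O)C=C)[C@H](OC)COCc1ccc(OC)cc1
F2 | step 17 | (5R)-3-(acetoxymethyl)-5-[(1E,5Z,7S)-2-(TBDPSO-methyl)-6-(TBSO-methyl)-7-methoxy-8-(PMBO)octa-1,5-dien-1-yl]furan-2(5H)-one | CC(C)(C)[Si](C)(C)OC/C(=C/CC/C(CO[Si](c1ccccc1)(c1ccccc1)C(C)(C)C)=C\[C@H]1OC(=O)C(COC(C)=O)=C1)[C@H](OC)COCc1ccc(OC)cc1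
F3 | step 17 | (5R)-3-(acetoxymethyl)-5-[(1E,5Z,7S)-2-(TBDPSO-methyl)-6-(TBSO-methyl)-8-hydroxy-7-methoxyocta-1,5-dien-1-yl]furan-2(5H)-one | CC(C)(C)[Si](C)(C)OC/C(=C/CC/C(CO[Si](c1ccccc1)(c1ccccc1)C(C)(C)C)=C\[C@H]1OC(=O)C(COC(C)=O)=C1)[C@H](OC)CO
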